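By the last reading of Friday's run, at 8.00 min, the left-handed substrate stands at 41.4% and the right-handed substrate at 49.3%, though they were charged equally, and the left-handed product has reached 9.2%. In these flasks the single-handed free catalyst turns substrate and partner into product, a kinetic resolution, while the racemization catalyst turns each substrate into the other. Monday's flask is the one asked about, followed so far for 60.0 s.

the same everywhere: left-handed substrate 0.37 M; right-handed substrate 0.37 M; partner 1.48 M; racemization catalyst 2.9 mM
- Monday's: free catalyst 0.85 mM; the very flask that is asked about, followed so far
- Friday's: free catalyst 0.57 mM; run made earlier
- flask: free catalyst 0.85 mM; time 8.0 min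

- Monday's (time / s: left-handed substrate / %, right-handed substrate / %, left-handed product / %): 10.0: 49.7, 50.1, 0; 15.0: 49.8, 49.9, 0.5; 25.0: 49.6, 50.3, 0; 40.0: 49.0, 49.6, 0.2; 60.0: 48.9, 48.8, 1.7
- Friday's (time / min: left-handed substrate / %, right-handed substrate / %, left-handed product / %): 0.667: 49.3, 50.5, 1.1; 2.00: 47.2, 49.6, 3.0; 4.00: 45.1, 49.5, 4.1; 6.00: 44.1, 49.1, 7.2; 8.00: 41.4, 49.3, 9.2

(scatter of a reading: 0.5 percentage points)

- free catalyst is single-handed; left-handed substrate and right-handed substrate are mirror images of each other, charged as a racemate, each of them at the stated concentration
- an excess is the difference of the two amounts in percent of their sum
- an excess is below zero if the other one leads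

- part of the left-handed substrate and right-handed substrate charged together that has reacted at 8.0 min
- excess of left-handed product over right-handed product in the product at 8.0 min
- excess of right-handed substrate over left-handed substrate among what is left of the two at 8.0 min

The late readings carry a balance. Each point of left-handed product widens the gap between the substrates by one; each point of right-handed product narrows it by one, and each point racemized from right to left narrows it by two. The gap share, the right-handed substrate minus the left-handed substrate, divided by the left-handed product, is therefore one where neither leak runs. Friday's last 3 readings pooled give 0.844; the last one gives 0.859 and the one before it 0.694, so the pooled figure is a reading that carries their scatter.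

Monday's flask has 0.85 mM of free catalyst against Friday's 0.57 mM. If the product scales with that catalyst, Friday's gain predicts 1.71% at 60.0 s, and Monday's reading is 1.7%, with a scatter of 0.5 percentage points. At 40.0 s the same scaling predicts 1.14% against Monday's reading of 0.2%, so the scaling stays an assumption. The same scaling gives 13.7% of left-handed product at 8.0 min. Carried over from Friday's run as an assumption, the gap share then gives a gap of 12 points and a substrate excess near 13.4%. Friday's unaccounted remainder, 0.100%, lies within the scatter, so the right-handed product and the product excess stay open.

The forecast gave 13.5% reacted (10.5% to 16%), a product excess of 81% (68% to 92%) and a substrate excess of 12.5% (9.5% to 15.5%), calling the flask “essentially simple kinetic resolution on this timescale”; the reckoning here puts the substrate excess higher than that.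

The flask gives 12.7% reacted, a product excess of 88.7% and a substrate excess of 11.3%.

    partner + free catalyst + right-handed substrate → free catalyst + right-handed product (k = 2.10 M⁻² min⁻¹)
    partner → decomposition product (k = 8.87 × 10⁻⁵ min⁻¹)
    partner + free catalyst + left-handed substrate → free catalyst + left-handed product (k = 39.1 M⁻² min⁻¹)
    left-handed substrate + racemization catalyst ⇌ right-handed substrate + racemization catalyst, rate k4*[racemization catalyst]*[left-handed substrate] forward; the back reaction follows from the equilibrium constant (k = 39.5 M⁻¹ min⁻¹)
    2 racemization catalyst → spent catalyst (k = 241 M⁻¹ min⁻¹)
    2 free catalyst ⇌ resting dimer, settled at all times (K = 330 M⁻¹)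

At 8.00 min the asked flask holds 12.0% of left-handed product, below the 13.7% reckoned, with 28.6% of the catalyst charged in the resting dimer, and its gap share is 0.824 against the 0.844 read from Friday's readings. In that flask at 8.00 min the free catalyst's route uses left-handed substrate 3.5 times as fast as the forward racemization step alone, up from 1.8 at 3.68 min, and the racemization catalyst stands at 8.21% of its charge. The neighbour charged with 0.0021 M of free catalyst holds 20.3% of left-handed product, and its gap share is 0.812.

(Readings and results were computed for substances that don't exist.)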